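**Plan**
Ring A (C1–OH, C2–OAr, C3–C6 each bearing Br) is taken back through its keto tautomer to a 5,6-dioxygenated tetrabromocyclohexa-1,3-diene and cut at C2–C3 and C1–C6. The sulfone S=O bonds, the enol O–Si bond and the ArO–CH2 bond are cut last.
The cut is possible because C3–C6 with their four contiguous bromines form a mirror-symmetric tetrabromobutadiene unit (delivered as tetrabromothiophene 1,1-dioxide), while C1–C2 with their two different oxygens form a cis-1,2-dioxygenated ethene.
Forward: ring B is bought intact as 2,4-dibromophenol and receives the two-carbon unit as a Z silyl enol ether. Ring A is then closed in one cycloaddition/SO2-extrusion step and aromatised by desilylation and alcohol oxidation.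
Stereochemistry: the target has none. C1 and C2 are sp3 only between steps 5 and 7, arise cis (racemic) from the Z alkene by suprafacial addition, and vanish on tautomerisation.

Key step: step 5

Remark: the target has no stereocentre and no configurationally stable axis, so "single enantiomer" is taken to mean the one achiral constitution; the transient sp3 centres are made racemic.

**Step 1**
Reactants: 1 tetrabromothiophene
Product: 2 tetrabromothiophene 1,1-dioxide
Conditions: CF3CO3H [H2O2, (CF3CO)2O], CH2Cl2, 0 °C → rt
Reagents that add atoms: trifluoroperacetic acid, OOC(=O)C(F)(F)F (formed in the flask from hydrogen peroxide, OO, and trifluoroacetic anhydride)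
Why: Electrophilic S-oxidation of a thiophene to its sulfone needs a strong peracid when the ring is this electron-poor, and the fully halogenated dioxide should neither dimerise nor be epoxidised.

**Step 2**
Reactants: 3 2,4-dibromophenol; 4 bromoacetaldehyde diethyl acetal
Product: 5 2,4-dibromo-1-(2,2-diethoxyethoxy)benzene
Conditions: K2CO3, DMF, 110 °C
Reagents that add atoms: none
Why: Williamson ether synthesis of an acidic phenoxide on a primary bromide; the acetal is inert to carbonate.

**Step 3**
Reactants: 5 2,4-dibromo-1-(2,2-diethoxyethoxy)benzene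
Product: 6 (2,4-dibromophenoxy)acetaldehyde
Conditions: 1 M aq. HCl, THF, 60 °C; azeotropic drying (PhMe), used at once
Reagents that add atoms: water, O
Why: Acid-catalysed acetal hydrolysis; the dibrominated ring is too electron-poor to cyclise onto the oxocarbenium ion (benzofuran formation) in dilute aqueous acid.

**Step 4**
Reactants: 6 (2,4-dibromophenoxy)acetaldehyde
Product: 7 (Z)-tert-butyl{[2-(2,4-dibromophenoxy)ethenyl]oxy}dimethylsilane
Conditions: TBSOTf, Et3N, CH2Cl2, 0 °C → rt; Et3N-deactivated silica
Reagents that add atoms: tert-butyldimethylsilyl trifluoromethanesulfonate, CC(C)(C)[Si](C)(C)OS(=O)(=O)C(F)(F)F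
Why: Soft enolisation with O-silylation (silyl triflate/tertiary amine) converts an aldehyde into its silyl enol ether, α-oxygenated aldehydes being expected to favour the Z isomer; a minor E isomer would only give the trans diastereomer of the cycloadduct, which leads to the same arene.

**Step 5**
Reactants: 2 tetrabromothiophene 1,1-dioxide; 7 (Z)-tert-butyl{[2-(2,4-dibromophenoxy)ethenyl]oxy}dimethylsilane
Product: 9 cis-tert-butyl{[2,3,4,5-tetrabromo-6-(2,4-dibromophenoxy)cyclohexa-2,4-dien-1-yl]oxy}dimethylsilane (racemic), via bridged sulfone cycloadduct 8 (not isolated)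
Conditions: PhMe, 25 → 60 °C, Ar sweep (−SO2), dark, 2,6-di-tert-butyl-4-methylpyridine (5 mol %)
Reagents that add atoms: none
Why: The LUMO of the electron-poor sulfone diene 2 and the HOMO of the cis-dioxygenated enol ether 7 combine in a concerted, suprafacial inverse-electron-demand Diels–Alder reaction through the sulfone α-carbons to give the 7-thiabicyclo[2.2.1]heptene dioxide 8, which loses SO2 by thermally allowed cheletropic extrusion under the same conditions and unveils the 1,3-diene 9. The closest known reaction type is the cycloaddition/SO2 extrusion of tetrahalothiophene 1,1-dioxides with alkenes to tetrahalocyclohexa-1,3-dienes. Ring A closes as a six-membered carbocycle by intermolecular [4+2] cycloaddition, the C2–C3 and C1–C6 bonds (target numbering) being made in the same step. The new centres C1 and C2 should come out cis because the Z geometry of 7 is transferred suprafacially; no facial or endo/exo control is needed, since 7 is achiral, the bridge is lost and both centres are erased in step 7. No regiochemical question exists because the diene is mirror-symmetric; what the step needs is cycloaddition in preference to polar Michael-type addition and survival of 9 without loss of silanol or aryloxide, which the apolar solvent, the acid scavenger, the SO2 sweep, the moderate temperature and the robust TBS ether are meant to secure.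

**Step 6**
Reactants: 9 cis-tert-butyl{[2,3,4,5-tetrabromo-6-(2,4-dibromophenoxy)cyclohexa-2,4-dien-1-yl]oxy}dimethylsilane
Product: 10 cis-2,3,4,5-tetrabromo-6-(2,4-dibromophenoxy)cyclohexa-2,4-dien-1-ol (racemic)
Conditions: HF·pyridine, THF/pyridine, 0 °C → rt
Reagents that add atoms: none
Why: Fluoride-driven cleavage of the Si–O bond under buffered, non-basic conditions avoids base-induced β-elimination of aryloxide, and the four bromines and the β-aryloxy group should disfavour ionisation at the carbinol carbon, so the dienol is expected to persist with both centres untouched.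

**Step 7**
Reactants: 10 cis-2,3,4,5-tetrabromo-6-(2,4-dibromophenoxy)cyclohexa-2,4-dien-1-ol
Product: 12 3,4,5,6-tetrabromo-2-(2,4-dibromophenoxy)phenol (target), via 6H-dienone tautomer 11 (not isolated)
Conditions: Dess–Martin periodinane, CH2Cl2, 0 °C → rt; aq. Na2S2O3 then dilute HCl work-up
Reagents that add atoms: none
Why: Dess–Martin oxidation of the secondary allylic alcohol under near-neutral conditions gives dienone 11, whose remaining sp3 C–H is α to the carbonyl and should enolise irreversibly to the aromatic phenol, removing the last stereocentre.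

**Compound list**
1 | tetrabromothiophene | Brc1sc(Br)c(Br)c1Br | starting material
2 | tetrabromothiophene 1,1-dioxide | O=S1(=O)C(Br)=C(Br)C(Br)=C1Br | intermediate
3 | 2,4-dibromophenol | Oc1ccc(Br)cc1Br | starting material
4 | bromoacetaldehyde diethyl acetal (2-bromo-1,1-diethoxyethane) | CCOC(CBr)OCC | starting material
5 | 2,4-dibromo-1-(2,2-diethoxyethoxy)benzene | CCOC(COc1ccc(Br)cc1Br)OCC | intermediate
6 | (2,4-dibromophenoxy)acetaldehyde | O=CCOc1ccc(Br)cc1Br | intermediate
7 | (Z)-tert-butyl{[2-(2,4-dibromophenoxy)ethenyl]oxy}dimethylsilane | CC(C)(C)[Si](C)(C)O/C=C\Oc1ccc(Br)cc1Br | intermediate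
8 | 1,2,3,4-tetrabromo-5-(tert-butyldimethylsilyloxy)-6-(2,4-dibromophenoxy)-7-thiabicyclo[2.2.1]hept-2-ene 7,7-dioxide (5,6-cis, both oxygens endo drawn, racemic; the exo adduct gives the same diene) | CC(C)(C)[Si](C)(C)O[C@H]1[C@@H](Oc2ccc(Br)cc2Br)[C@@]2(Br)C(Br)=C(Br)[C@]1(Br)S2(=O)=O | intermediate (formed in the flask, not isolated)
9 | cis-tert-butyl{[2,3,4,5-tetrabromo-6-(2,4-dibromophenoxy)cyclohexa-2,4-dien-1-yl]oxy}dimethylsilane (racemic, one enantiomer drawn) | CC(C)(C)[Si](C)(C)O[C@H]1[C@@H](Oc2ccc(Br)cc2Br)C(Br)=C(Br)C(Br)=C1Br | intermediate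
10 | cis-2,3,4,5-tetrabromo-6-(2,4-dibromophenoxy)cyclohexa-2,4-dien-1-ol (racemic, one enantiomer drawn) | O[C@H]1[C@@H](Oc2ccc(Br)cc2Br)C(Br)=C(Br)C(Br)=C1Br | intermediate
11 | 2,3,4,5-tetrabromo-6-(2,4-dibromophenoxy)cyclohexa-2,4-dien-1-one (racemic, one enantiomer drawn) | O=C1[C@@H](Oc2ccc(Br)cc2Br)C(Br)=C(Br)C(Br)=C1Br | intermediate (formed in the flask, not isolated)
12 | 3,4,5,6-tetrabromo-2-(2,4-dibromophenoxy)phenol | Oc1c(Br)c(Br)c(Br)c(Br)c1Oc1ccc(Br)cc1Br | target

**Step count and risks**
Total: 7 steps. Longest linear sequence: 6 steps (steps 2–7, from 3 and 4); the diene branch is one step.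

Most likely to fail, in order:

Step 5. The strongly polarised partners may combine stepwise (Michael-type attack of the enol silane on the sulfone with silyl transfer) instead of cycloadding. The diene, once formed, may also aromatise early by losing silanol or aryloxide, which removes one ring oxygen for good. The fallback keeps the same two C–C bonds but raises the dienophile to the carboxylic oxidation level; it sets out from 3 (with 2 unchanged) and returns at 11. Phenol 3 would be alkylated with methyl bromoacetate (K2CO3, acetone) to methyl (2,4-dibromophenoxy)acetate F1. Enolisation with LiHMDS, an amide base that should not metalate the bromoarene, and trapping with TBSCl (THF–DMPU, −78 °C) should give (Z)-tert-butyl{[2-(2,4-dibromophenoxy)-1-methoxyethenyl]oxy}dimethylsilane F2. Warming F2 with 2 in toluene should give 1,2,3,4-tetrabromo-5-(tert-butyldimethylsilyloxy)-6-(2,4-dibromophenoxy)-5-methoxy-7-thiabicyclo[2.2.1]hept-2-ene 7,7-dioxide F3, which loses SO2 to tert-butyl{[2,3,4,5-tetrabromo-6-(2,4-dibromophenoxy)-1-methoxycyclohexa-2,4-dien-1-yl]oxy}dimethylsilane F4. In F4 the doubly oxygenated carbon carries no hydrogen, so no elimination toward an arene can remove a ring oxygen. HF·pyridine would take off silicon, the hemiketal would expel methanol, and dienone 11 would result and tautomerise to 12.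

Step 6. Ionisation at the carbinol carbon or β-elimination during unmasking (and again under the oxidant of step 7) would dehydrate or de-aryloxylate the dienol to an arene lacking one oxygen. The fallback aromatises before the oxygen is freed; it sets out from 9 and returns at 12, bypassing 10 and 11. Diene 9 would be dehydrogenated with DDQ (PhCl, 80 °C) by hydride abstraction from the silyloxy-bearing allylic C–H and proton loss, giving tert-butyl[2,3,4,5-tetrabromo-6-(2,4-dibromophenoxy)phenoxy]dimethylsilane F5. The aryl silyl ether would then be cleaved with TBAF/AcOH (THF, 0 °C) to 12.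

Step 4. Amine-promoted self-aldol condensation of the unhindered, enolisable α-aryloxy aldehyde may outrun O-silylation, and the enol silane may hydrolyse during purification. The fallback uses an enol ester made under acid catalysis; it sets out from 6 and returns at 10. Aldehyde 6 would be heated with isopropenyl acetate and catalytic TsOH to give (Z)-2-(2,4-dibromophenoxy)ethenyl acetate F6 (the E isomer would serve equally). Cycloaddition of F6 with 2 (PhMe, 80–100 °C) should give 1,2,3,4-tetrabromo-6-(2,4-dibromophenoxy)-7,7-dioxo-7-thiabicyclo[2.2.1]hept-2-en-5-yl acetate F7 and, after SO2 loss, cis-2,3,4,5-tetrabromo-6-(2,4-dibromophenoxy)cyclohexa-2,4-dien-1-yl acetate F8. Reductive removal of the acetate with DIBAL-H (CH2Cl2, −78 °C), which needs neither acid nor base, would give dienol 10.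

**Further compounds**
F1 | step 5 | methyl (2,4-dibromophenoxy)acetate | COC(=O)COc1ccc(Br)cc1Br
F2 | step 5 | (Z)-tert-butyl{[2-(2,4-dibromophenoxy)-1-methoxyethenyl]oxy}dimethylsilane | CO/C(O[Si](C)(C)C(C)(C)C)=C/Oc1ccc(Br)cc1Br
F3 | step 5 | 1,2,3,4-tetrabromo-5-(tert-butyldimethylsilyloxy)-6-(2,4-dibromophenoxy)-5-methoxy-7-thiabicyclo[2.2.1]hept-2-ene 7,7-dioxide (one diastereomer drawn, racemic) | CC(C)(C)[Si](C)(C)O[C@@]1(OC)[C@@H](Oc2ccc(Br)cc2Br)[C@@]2(Br)C(Br)=C(Br)[C@]1(Br)S2(=O)=O
F4 | step 5 | tert-butyl{[2,3,4,5-tetrabromo-6-(2,4-dibromophenoxy)-1-methoxycyclohexa-2,4-dien-1-yl]oxy}dimethylsilane (silyloxy cis to aryloxy drawn, racemic) | CC(C)(C)[Si](C)(C)O[C@@]1(OC)[C@@H](Oc2ccc(Br)cc2Br)C(Br)=C(Br)C(Br)=C1Br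
F5 | step 6 | tert-butyl[2,3,4,5-tetrabromo-6-(2,4-dibromophenoxy)phenoxy]dimethylsilane | CC(C)(C)[Si](C)(C)Oc1c(Br)c(Br)c(Br)c(Br)c1Oc1ccc(Br)cc1Br
F6 | step 4 | (Z)-2-(2,4-dibromophenoxy)ethenyl acetate | CC(=O)O/C=C\Oc1ccc(Br)cc1Br
F7 | step 4 | 1,2,3,4-tetrabromo-6-(2,4-dibromophenoxy)-7,7-dioxo-7-thiabicyclo[2.2.1]hept-2-en-5-yl acetate (5,6-cis, endo drawn, racemic) | CC(=O)O[C@H]1[C@@H](Oc2ccc(Br)cc2Br)[C@@]2(Br)C(Br)=C(Br)[C@]1(Br)S2(=O)=O
F8 | step 4 | cis-2,3,4,5-tetrabromo-6-(2,4-dibromophenoxy)cyclohexa-2,4-dien-1-yl acetate (racemic, one enantiomer drawn) | CC(=O)O[C@H]1[C@@H](Oc2ccc(Br)cc2Br)C(Br)=C(Br)C(Br)=C1Br
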